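**Plan**
1. Retrosynthesis: first the two MOM acetals are cut, then the C2–C1′ bond between ring C and ring B, giving 7-(methoxymethoxy)chromone and a ring B arylboronic acid. The boronic acid is cut at C1′–B (C–H borylation), then at the ArCH2–prenyl bond, then at C3′–O, back to 2,6-dibromoanisole.
2. Forward: ring B is elaborated linearly (Br to OH, MOM ether, prenylation, C–H borylation) and joined to the chromone in the penultimate step. Rings A and C are bought intact, no ring is constructed, and the last step removes both MOM groups.
3. Enabling features: C2 is the β-carbon of the C4 ketone of ring C, so at the chromone oxidation level C2=C3 is a prochiral acceptor for an aryl–metal. In ring B the adjacent C3′–O, C4′–OMe and C5′–prenyl groups leave C1′–H as the only ring C–H without an ortho substituent, so sterically controlled borylation marks exactly the carbon to be joined.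
4. Stereochemistry: the only stereocentre, C2 (S), is created in the fragment union by a chiral bisphosphine–rhodium catalyst (enantioface-selective aryl insertion) and is not touched afterwards.

Key step: step 6

Assumption: L = (S)-MeO-F12-BIPHEP, (S)-2,2′-bis[bis(3,4,5-trifluorophenyl)phosphino]-6,6′-dimethoxy-1,1′-biphenyl. Its (S) antipode is taken to give the (2S) product by analogy with (S)-biaryl bisphosphine–rhodium catalysts giving (S)-3-arylcyclohexanones (the same face of the enone); if a test run shows the opposite sense, (R)-L is used with nothing else changed.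

**Route**

Step 1
Reactants: 1 2,6-dibromoanisole (1,3-dibromo-2-methoxybenzene)
Product: 4 3-bromo-2-methoxyphenol, via aryllithium 2 (not isolated), via dimethyl arylboronate 3 (not isolated)
Conditions: n-BuLi (1.0 equiv), THF, −78 °C; B(OMe)3, −78 °C → rt; AcOH, 30% aq H2O2, 0 °C → rt
Reagents that add atoms: hydrogen peroxide, OO
Why: Bromine–lithium exchange at one of the two equivalent C–Br bonds is fast and self-limiting with one equivalent of n-BuLi, and trapping as the boronate followed by oxidative 1,2-aryl migration from boron to oxygen (borylation–oxidation of an aryl halide) should place the hydroxyl exactly where the bromine was.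

Step 2
Reactants: 4 3-bromo-2-methoxyphenol
Product: 5 1-bromo-2-methoxy-3-(methoxymethoxy)benzene
Conditions: MOMCl, K2CO3, acetone, 0 °C → rt
Reagents that add atoms: chloromethyl methyl ether (MOMCl), COCCl
Why: O-alkylation of the phenoxide with MOMCl (Williamson-type acetal formation) should mask the acidic OH for the organolithium, borylation and conjugate-addition steps.

Step 3
Reactants: 5 1-bromo-2-methoxy-3-(methoxymethoxy)benzene; 6 prenyl bromide (1-bromo-3-methylbut-2-ene)
Product: 8 2-methoxy-1-(methoxymethoxy)-3-(3-methylbut-2-en-1-yl)benzene, via aryllithium 7 (not isolated)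
Conditions: n-BuLi (1.0 equiv), THF, −78 °C; CuBr·SMe2 (10 mol %); 6, −78 → 0 °C
Reagents that add atoms: none
Why: Bromine–lithium exchange, much faster than ortho-deprotonation at −78 °C, gives an aryllithium stabilised by the flanking methoxy group, and copper-catalysed allylic substitution at the unhindered primary carbon of prenyl bromide (SN2 mode) should give the linear prenyl arene.

Step 4
Reactants: 8 2-methoxy-1-(methoxymethoxy)-3-(3-methylbut-2-en-1-yl)benzene
Product: 10 [4-methoxy-3-(methoxymethoxy)-5-(3-methylbut-2-en-1-yl)phenyl]boronic acid, via pinacol arylboronate 9 (not isolated)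
Conditions: B2pin2 (0.6 equiv), [Ir(OMe)(cod)]2 (1.5 mol %), 4,4′-di-tert-butyl-2,2′-bipyridine (3 mol %), THF, 80 °C; then NaIO4, NH4OAc, acetone/H2O, rt
Reagents that add atoms: bis(pinacolato)diboron, CC1(C)OB(OC1(C)C)B1OC(C)(C)C(C)(C)O1; water, O
Why: Iridium-catalysed aromatic C–H borylation is governed by sterics, so the trisboryl complex of trivalent iridium should activate only C5–H, the one ring C–H of this 1,2,3-trisubstituted arene with no ortho substituent, while the hindered trisubstituted olefin is expected to stay intact; periodate cleavage of the liberated pinacol then drives hydrolysis of the ester to the boronic acid.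

Step 5
Reactants: 11 7-hydroxy-4H-chromen-4-one (7-hydroxychromone)
Product: 12 7-(methoxymethoxy)-4H-chromen-4-one
Conditions: MOMCl, K2CO3, acetone, rt
Reagents that add atoms: chloromethyl methyl ether (MOMCl), COCCl
Why: O-alkylation of the phenoxide with MOMCl (Williamson-type acetal formation) removes the acidic 7-OH, whose phenoxide would otherwise deactivate the chromone as an acceptor and protonate the arylrhodium species.

Step 6
Reactants: 10 [4-methoxy-3-(methoxymethoxy)-5-(3-methylbut-2-en-1-yl)phenyl]boronic acid; 12 7-(methoxymethoxy)-4H-chromen-4-one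
Product: 13 (2S)-2-[4-methoxy-3-(methoxymethoxy)-5-(3-methylbut-2-en-1-yl)phenyl]-7-(methoxymethoxy)-2,3-dihydro-4H-chromen-4-one
Conditions: 10 (1.5 equiv), [RhCl(C2H4)2]2 (1.5 mol %), L (3.3 mol %), aq KOH (10 mol %), CH2Cl2/H2O (10:1), 20 °C
Reagents that add atoms: none
Why: The hydroxo complex of monovalent rhodium formed in situ takes the aryl group of 10 by transmetalation from boron, the C2=C3 bond of chromone 12 coordinates with one enantioface exposed by the C2-symmetric bisphosphine, and migratory insertion into the aryl–rhodium bond forms the C2–aryl bond and an oxa-π-allyl rhodium enolate that water protonates at C3, returning Rh–OH. The closest known reaction type is the Hayashi–Miyaura asymmetric 1,4-addition of arylboronic acids to cyclic enones, which is established for chromones as a route to 2-arylchroman-4-ones. No ring is closed: rings A and C arrive intact in 12 and ring B in 10. The single stereocentre C2 is set under catalyst control by the (S)-configured ligand, whose quadrant blocking is expected to direct the aryl group to the face of C2 that gives the (2S) product, by analogy with the (S) sense obtained with (S)-biaryl bisphosphines on cyclohex-2-enone. The step needs 1,4- over 1,2-selectivity, no addition to the product ketone and no E1cB opening of ring C, which the electron-poor ligand (fast insertion and fast enolate protonation), the low hydroxide loading, CH2Cl2 as solvent and ambient temperature should secure. In the substrates, the absence of ortho substituents next to boron in 10 keeps transmetalation fast and the isolated trisubstituted prenyl olefin is not an acceptor for the arylrhodium species.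

Step 7
Reactants: 13 (2S)-2-[4-methoxy-3-(methoxymethoxy)-5-(3-methylbut-2-en-1-yl)phenyl]-7-(methoxymethoxy)-2,3-dihydro-4H-chromen-4-one
Product: 14 (2S)-7-hydroxy-2-[3-hydroxy-4-methoxy-5-(3-methylbut-2-en-1-yl)phenyl]-2,3-dihydro-4H-chromen-4-one (erylatissin C)
Conditions: HCl (ca. 1 M in MeOH), 25 → 40 °C
Reagents that add atoms: none
Why: Acid-catalysed transacetalisation to methanol should cleave both aryl MOM ethers, while the prenyl group, flanked only by OMe and H, cannot cyclise to a chroman and the C2 stereocentre, which is epimerised through base-mediated ring opening rather than by dilute acid, should be retained.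

**Compound list**
1 | 2,6-dibromoanisole (1,3-dibromo-2-methoxybenzene) | COc1c(Br)cccc1Br | starting material
2 | (3-bromo-2-methoxyphenyl)lithium | [Li]c1cccc(Br)c1OC | intermediate
3 | dimethyl (3-bromo-2-methoxyphenyl)boronate | COB(OC)c1cccc(Br)c1OC | intermediate
4 | 3-bromo-2-methoxyphenol | COc1c(O)cccc1Br | intermediate
5 | 1-bromo-2-methoxy-3-(methoxymethoxy)benzene | COCOc1cccc(Br)c1OC | intermediate
6 | prenyl bromide (1-bromo-3-methylbut-2-ene) | CC(C)=CCBr | starting material
7 | [2-methoxy-3-(methoxymethoxy)phenyl]lithium | [Li]c1cccc(OCOC)c1OC | intermediate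
8 | 2-methoxy-1-(methoxymethoxy)-3-(3-methylbut-2-en-1-yl)benzene | COCOc1cccc(CC=C(C)C)c1OC | intermediate
9 | 2-[4-methoxy-3-(methoxymethoxy)-5-(3-methylbut-2-en-1-yl)phenyl]-4,4,5,5-tetramethyl-1,3,2-dioxaborolane | COCOc1cc(B2OC(C)(C)C(C)(C)O2)cc(CC=C(C)C)c1OC | intermediate
10 | [4-methoxy-3-(methoxymethoxy)-5-(3-methylbut-2-en-1-yl)phenyl]boronic acid | COCOc1cc(B(O)O)cc(CC=C(C)C)c1OC | intermediate
11 | 7-hydroxy-4H-chromen-4-one (7-hydroxychromone) | O=c1ccoc2cc(O)ccc12 | starting material
12 | 7-(methoxymethoxy)-4H-chromen-4-one | COCOc1ccc2c(c1)occc2=O | intermediate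
13 | (2S)-2-[4-methoxy-3-(methoxymethoxy)-5-(3-methylbut-2-en-1-yl)phenyl]-7-(methoxymethoxy)-2,3-dihydro-4H-chromen-4-one | COCOc1cc([C@@H]2CC(=O)c3ccc(OCOC)cc3O2)cc(CC=C(C)C)c1OC | intermediate
14 | (2S)-7-hydroxy-2-[3-hydroxy-4-methoxy-5-(3-methylbut-2-en-1-yl)phenyl]-2,3-dihydro-4H-chromen-4-one (erylatissin C) | COc1c(O)cc([C@@H]2CC(=O)c3ccc(O)cc3O2)cc1CC=C(C)C | target

**Step count and risks**
Total step count: 7. Longest linear sequence: 6 steps (steps 1, 2, 3, 4, 6, 7); step 5 prepares the second fragment.

Steps most likely to fail:

Step 6. What may go wrong: insufficient enantioface discrimination on the electron-rich chromone, loss of the aryl group by protodeboronation, or erosion of the C2 configuration through opening of ring C at the rhodium enolate stage. The fallback gives up catalyst control and sets out from 10 and 12. A racemic Hayashi–Miyaura addition with the more active achiral [Rh(OH)(cod)]2 in dioxane/H2O should give the racemic flavanone F1. Its enantiomers are then separated by preparative chromatography on a cellulose tris(3,5-dimethylphenylcarbamate) stationary phase, and the (2S) enantiomer is 13, where the route is rejoined. The (2R) enantiomer F2 is recycled: KOH in MeOH opens ring C by retro-oxa-Michael reaction to the 2′-hydroxychalcone F3, and NaOAc in refluxing EtOH closes it again to F1.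

Step 4. What may go wrong: iridium-catalysed hydroboration or vinylic borylation at the prenyl olefin competing with arene C–H borylation, or over-borylation. The fallback borylates before any olefin is present and introduces the prenyl group last; it sets out from 5. Borylation of 5 under the same iridium conditions (again only the C–H meta to both flanking groups is open) should give the bromoaryl pinacol boronate F4, and NaIO4/NH4OAc should give the bromoarylboronic acid F5. The rhodium-catalysed asymmetric addition of F5 to 12 under the conditions of step 6, to which aryl bromides are inert, should give the (2S)-bromoflavanone F6. A Stille coupling of F6 with tributyl(3-methylbut-2-en-1-yl)stannane (Pd(PPh3)4, a zerovalent palladium catalyst, DMF, 90 °C, no base) then installs the prenyl group and comes back to the route at 13.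

Step 3. What may go wrong: attack of the aryl–metal at the γ-carbon of prenyl bromide (SN2′ mode), giving the 1,1-dimethylallyl isomer, and Wurtz-type homocoupling through halogen–metal exchange with the allylic bromide. The fallback builds the prenyl group in two stages and sets out from 5. The same bromine–lithium exchange followed by allyl bromide, whose two termini are equivalent, should give the allylarene F7. Olefin cross-metathesis of F7 with excess 2-methylbut-2-ene (second-generation Grubbs catalyst RuCl2(=CHPh)(PCy3)(H2IMes), CH2Cl2, 40 °C) then comes back to the route at 8.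

**Further compounds**
F1 | step 6 | racemic 2-[4-methoxy-3-(methoxymethoxy)-5-(3-methylbut-2-en-1-yl)phenyl]-7-(methoxymethoxy)-2,3-dihydro-4H-chromen-4-one | COCOc1cc(C2CC(=O)c3ccc(OCOC)cc3O2)cc(CC=C(C)C)c1OC
F2 | step 6 | (2R)-2-[4-methoxy-3-(methoxymethoxy)-5-(3-methylbut-2-en-1-yl)phenyl]-7-(methoxymethoxy)-2,3-dihydro-4H-chromen-4-one | COCOc1cc([C@H]2CC(=O)c3ccc(OCOC)cc3O2)cc(CC=C(C)C)c1OC
F3 | step 6 | (E)-1-[2-hydroxy-4-(methoxymethoxy)phenyl]-3-[4-methoxy-3-(methoxymethoxy)-5-(3-methylbut-2-en-1-yl)phenyl]prop-2-en-1-one | COCOc1ccc(C(=O)/C=C/c2cc(OCOC)c(OC)c(CC=C(C)C)c2)c(O)c1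
F4 | step 4 | 2-[3-bromo-4-methoxy-5-(methoxymethoxy)phenyl]-4,4,5,5-tetramethyl-1,3,2-dioxaborolane | COCOc1cc(B2OC(C)(C)C(C)(C)O2)cc(Br)c1OC
F5 | step 4 | [3-bromo-4-methoxy-5-(methoxymethoxy)phenyl]boronic acid | COCOc1cc(B(O)O)cc(Br)c1OC
F6 | step 4 | (2S)-2-[3-bromo-4-methoxy-5-(methoxymethoxy)phenyl]-7-(methoxymethoxy)-2,3-dihydro-4H-chromen-4-one | COCOc1cc([C@@H]2CC(=O)c3ccc(OCOC)cc3O2)cc(Br)c1OC
F7 | step 3 | 2-methoxy-1-(methoxymethoxy)-3-(prop-2-en-1-yl)benzene | C=CCc1cccc(OCOC)c1OC
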